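Set the impurity against the free catalyst before the first sample, and plan samples within minutes as well as at days.

the same everywhere: substrate 10 mM

| run | reagent | free catalyst | impurity | remark | time |
|---|---|---|---|---|---|
| red | 1.5 equiv | 0.14 mol% | 1 µM | run made earlier |  |
| grey | 1.5 equiv | 0.22 mol% | 1 µM | run made earlier |  |
| violet | 0.75 equiv | 0.1 mol% | 1 µM | run made earlier |  |
| flask | 1.50 equiv | 0.1 mol% | 1.0 µM |  | 15 d |

| run | time / d | uncatalysed product / % | target / % |
|---|---|---|---|
| red | 3.00 | 24 | 72 |
| red | 6.00 | 24 | 77 |
| red | 10.0 | 24 | 78 |
| red | 12.0 | 24 | 74 |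
| red | 15.0 | 20 | 75 |
| grey | 3.00 | 17 | 86 |
| grey | 6.00 | 15 | 84 |
| grey | 10.0 | 15 | 84 |
| grey | 12.0 | 13 | 85 |
| grey | 15.0 | 17 | 85 |
| violet | 1.25 | 18 | 59 |
| violet | 2.50 | 15 | 59 |
| violet | 4.00 | 14 | 58 |
| violet | 8.00 | 14 | 56 |
| violet | 15.0 | 14 | 58 |

(scatter of a reading: 2 percentage points)

* ratio of uncatalysed product to target at 8.0 min
* ratio of uncatalysed product to target at 15 d

- the numbers in the tables scatter with a standard deviation of 2 percentage points

In the red and grey runs, uncatalysed product and target stand flat from 3.00 d to 15.0 d within the scatter of 2 points, so each run's readings can be averaged into one end ratio of uncatalysed product to target. Suppose that the impurity removes free catalyst one for one, a supposition these readings barely test. The working loading is then the free catalyst charged minus the impurity, both as fractions of the substrate charged.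

The red run reads 0.309 on 0.130%, a product of 0.0401%. The grey run, a separate charge, reads 0.182 on 0.210%, a product of 0.0381%. The two ways agree, and their mean, 0.0391%, is the parity loading: end ratio times working loading, at fixed charges of 1.5 equiv of reagent and 10 mM of substrate. The violet run, at 0.75 equiv, stays out.

The flask has a working loading of 0.0900%, so this reckoning gives an end ratio of 0.435. It says nothing about 8.0 min: the earliest reading in any run comes at 1.25 d, far later.

The forecast puts the end ratio at 0.42 and the early ratio at 0.55, holding that “the instantaneous ratio should be higher”.

The flask gives 5.57 at 8.0 min and 0.442 at 15 d.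

    substrate ⇌ dormant form (K = 1.50, k = 0.00210 s⁻¹)
    free catalyst + impurity → spent catalyst (k = 4500 L mol⁻¹ s⁻¹)
    reagent + free catalyst + intermediate → free catalyst + target (k = 3200 L² mol⁻² s⁻¹)
    substrate + reagent → uncatalysed product (k = 0.0100 L mol⁻¹ s⁻¹)
    substrate + free catalyst → free catalyst + intermediate (k = 27.0 L mol⁻¹ s⁻¹)

The early ratio is ten times the forecast's, and the flask reaches equal uncatalysed product and target at 0.0486 d, later than the early sample. At 15.0 d, the flask's end ratio stands against a reckoned 0.435, with spent catalyst at 10.0% of the catalyst charged and the substrate, the limiting reagent, at 0%. The neighbour flask with 0.025 mol% of free catalyst has a working loading of 0.0150%, so the parity loading gives 2.61. That neighbour flask ends at 2.49, with spent catalyst at 40.0% of the catalyst charged and target at 28.7% of the substrate charged.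

(The earlier runs and the new flask were computed for substances that don't exist; scatter was added.)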